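## Retrosynthetic overview
1. Naphthalene numbering is used, with the side chain on C2 and the carbinol carbon as C1'. The end game frees the C5 and C8 phenols from methoxymethyl acetals and cuts the C1'–O acyl bond back to alcohol 13 and acid 15.
2. Quinone 12 comes from 1-naphthol 11 by para-oxidation, which adds the oxygen at C4. Naphthol 11 is the aromatised isomer of the 1,4-oxygen-bridged dihydronaphthalene 10, whose bridge oxygen stays on C1.
3. Feature used: ring B (C4a, C5, C6, C7, C8, C8a) carries the same oxygen substituent at C5 and C8, one on each side of the C4a–C8a bond, so it equals a symmetrical 3,6-dioxygenated benzyne. Ring A (C1–C4, oxygen at C1 and C4, chain at C2) equals a 3-substituted furan.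
4. Key disconnection: C1–C8a and C4–C4a, by [4+2] addition of aryne 9 (from bromide 2) to furan 7. Ring B is bought with bromohydroquinone, and ring A is the only ring made (bridged in step 5, aromatic in step 6).
5. C1' (S) is set before the cycloaddition by asymmetric allylboration of furan-3-carbaldehyde. Cross-metathesis then turns allyl into prenyl.

Key step: step 5

Remark: C1' of the target is S (alkannin series). The naphthazarin tautomers interconvert rapidly, so the drawn tautomer with the side chain on the quinone ring stands for the compound.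

## Route

Step 1
Reactants: 1 bromohydroquinone
Product: 2 2-bromo-1,4-bis(methoxymethoxy)benzene
Conditions: NaH, MOMCl, DMF, 0 °C → rt
Reagents that add atoms: chloromethyl methyl ether (MOMCl), COCCl
Why: Williamson-type O-alkylation of the bis-phenoxide gives the bis-acetal, whose oxygens later help to acidify H3 and can be removed under mild chelating Lewis-acid conditions.

Step 2
Reactants: 3 furan-3-carbaldehyde
Product: 5 (1S)-1-(furan-3-yl)but-3-en-1-ol, via borinate ester 4 (not isolated)
Conditions: allylB(Ipc)2 [Ipc from (+)-α-pinene, 1 M in pentane], Et2O, −78 °C; then NaOH, H2O2, 0 °C → rt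
Reagents that add atoms: B-allyldiisopinocampheylborane from (+)-α-pinene, C=CCB([C@@H]1C[C@@H]2C[C@H]([C@H]1C)C2(C)C)[C@@H]1C[C@@H]2C[C@H]([C@H]1C)C2(C)C
Why: Brown asymmetric allylboration runs through a closed chair (Zimmerman–Traxler) transition state in which the Ipc groups from (+)-α-pinene deliver allyl to the Si face of the aldehyde, the sense known for aromatic aldehydes, which sets C1' as S before alkaline H2O2 cleaves borinate 4.

Step 3
Reactants: 5 (1S)-1-(furan-3-yl)but-3-en-1-ol
Product: 6 (1S)-1-(furan-3-yl)-4-methylpent-3-en-1-ol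
Conditions: 2-methylbut-2-ene (large excess), second-generation Grubbs catalyst (H2IMes)(PCy3)Cl2Ru=CHPh (cat.), CH2Cl2, 40 °C
Reagents that add atoms: 2-methylbut-2-ene, CC=C(C)C
Why: Olefin cross-metathesis of a terminal alkene with excess 2-methylbut-2-ene exchanges =CH2 for =CMe2 (the standard allyl-to-prenyl conversion), tolerates the carbinol and the furan, and does not involve C1'.

Step 4
Reactants: 6 (1S)-1-(furan-3-yl)-4-methylpent-3-en-1-ol
Product: 7 tert-butyl{[(1S)-1-(furan-3-yl)-4-methylpent-3-enyl]oxy}dimethylsilane
Conditions: TBSCl, imidazole, DMF, rt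
Reagents that add atoms: tert-butyldimethylsilyl chloride, CC(C)(C)[Si](C)(C)Cl
Why: Standard imidazole-promoted silylation at oxygen retains C1' and gives an ether that is inert to LDA and is a poor leaving group for the later acid step.

Step 5
Reactants: 2 2-bromo-1,4-bis(methoxymethoxy)benzene; 7 tert-butyl{[(1S)-1-(furan-3-yl)-4-methylpent-3-enyl]oxy}dimethylsilane
Product: 10 2-[(1S)-1-(tert-butyldimethylsilyloxy)-4-methylpent-3-enyl]-5,8-bis(methoxymethoxy)-1,4-dihydro-1,4-epoxynaphthalene (both bridgehead diastereomers; the 1R,4S form is drawn), via 2-bromo-3-lithio-1,4-bis(methoxymethoxy)benzene 8 (not isolated), via 3,6-bis(methoxymethoxy)benzyne 9 (not isolated)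
Conditions: 7 (1 equiv), 2 (2.5 equiv), THF, −78 °C; LDA (LiN(iPr)2, 2.6 equiv) added slowly; −78 °C → rt
Reagents that add atoms: none
Why: LDA removes H3 of 2 to give aryllithium 8, which loses LiBr on warming, and the resulting aryne 9 adds suprafacially in a concerted [4+2] (Diels–Alder) step across the two α-carbons of furan 7, forming C1–C8a and C4–C4a. The closest known reaction type is the trapping of 3,6-dialkoxybenzynes, generated from 2-halo-1,4-dialkoxybenzenes with lithium amides, by furans (3-substituted ones included) to give 1,4-epoxy-1,4-dihydronaphthalenes. Ring A closes as a six-membered carbocycle by intermolecular cycloaddition, both bonds forming in one event, with the furan oxygen left as a bridge between C1 and C4. The bridge ties the two new centres C1 and C4 to each other, the remote C1' centre is not expected to control their sense, and so both diastereomers should form and both lose these centres in step 6. No regioselectivity is required because the groups next to the triple bond are identical, so either orientation of 7 gives one constitution. The selectivities that are needed are deprotonation at H3 rather than at a furan α-position, secured by the joint acidifying effect of Br and the acetal oxygen, and capture of 9 by the furan diene rather than by the prenyl alkene or by diisopropylamine, served by the high reactivity of furans toward arynes and by using 2 and LDA in excess, while C1' has no acidic hydrogen and stays S.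

Step 6
Reactants: 10 the oxygen-bridged cycloadduct (diastereomer mixture)
Product: 11 2-[(1S)-1-(tert-butyldimethylsilyloxy)-4-methylpent-3-enyl]-5,8-bis(methoxymethoxy)naphthalen-1-ol
Conditions: TFA (cat.), CH2Cl2, −20 → 0 °C; Et3N quench; used without delay
Reagents that add atoms: none
Why: In this known acid-catalysed ring opening and aromatisation of a 1,4-epoxy-1,4-dihydronaphthalene to a 1-naphthol, the protonated bridge should break at C4–O because that cation is benzylic to the C5-oxygenated ring and allylic with its far end on substituted C2, loss of H1 then gives 11, opening in the other sense would give a naphthol with an equally free para position that leads to the same quinone 12, and catalytic acid in a dry non-nucleophilic solvent should spare acetals, silyl ether and alkene.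

Step 7
Reactants: 11 the 1-naphthol
Product: 12 2-[(1S)-1-(tert-butyldimethylsilyloxy)-4-methylpent-3-enyl]-5,8-bis(methoxymethoxy)naphthalene-1,4-dione
Conditions: (KSO3)2NO (2.5 equiv), KH2PO4 buffer, acetone–H2O, 0 °C → rt
Reagents that add atoms: potassium nitrosodisulfonate (KSO3)2NO, [K+].[K+].[O]N(S(=O)(=O)[O-])S(=O)(=O)[O-]
Why: In the Teuber oxidation one equivalent of the radical abstracts the phenolic hydrogen and a second couples at the free para carbon C4 and collapses to the 1,4-quinone, while the aryl acetals of ring B, the silyl ether and the alkene are inert at near-neutral pH.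

Step 8
Reactants: 12 the silylated quinone
Product: 13 2-[(1S)-1-hydroxy-4-methylpent-3-enyl]-5,8-bis(methoxymethoxy)naphthalene-1,4-dione
Conditions: HF·pyridine, pyridine, THF, 0 °C → rt
Reagents that add atoms: none
Why: Fluoride-driven Si–O cleavage under buffered conditions avoids the basic fluoride sources that damage quinones, keeps the acetals and does not break the C1'–O bond, so S is retained.

Step 9
Reactants: 14 3-hydroxy-3-methylbutanoic acid
Product: 15 3-acetoxy-3-methylbutanoic acid
Conditions: AcCl, CH2Cl2, 0 °C → rt; aqueous work-up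
Reagents that add atoms: acetyl chloride, CC(=O)Cl
Why: O-acetylation of the tertiary alcohol with acetyl chloride in the absence of base avoids β-elimination, and any mixed anhydride at the carboxyl group is hydrolysed on work-up.

Step 10
Reactants: 13 the quinone alcohol; 15 3-acetoxy-3-methylbutanoic acid
Product: 17 (1S)-1-[5,8-bis(methoxymethoxy)-1,4-dioxo-1,4-dihydronaphthalen-2-yl]-4-methylpent-3-enyl 3-acetoxy-3-methylbutanoate, via O-acylisourea 16 (not isolated)
Conditions: DCC, DMAP (cat.), CH2Cl2, 0 °C → rt
Reagents that add atoms: none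
Why: Steglich esterification is the usual way to acylate the side-chain hydroxyl in this naphthoquinone family, it transfers the acyl group to oxygen so that C1' stays S, and low temperature with only catalytic DMAP limits loss of acetic acid from the activated acid.

Step 11
Reactants: 17 the bis-acetal ester
Product: 18 (1S)-1-(5,8-dihydroxy-1,4-dioxo-1,4-dihydronaphthalen-2-yl)-4-methylpent-3-enyl 3-acetoxy-3-methylbutanoate (target)
Conditions: MgBr2·OEt2 (excess), CH2Cl2–Et2O, 0 °C → rt; aq NH4Cl
Reagents that add atoms: none
Why: In this chelation-assisted Lewis-acid cleavage of aryl methoxymethyl ethers, magnesium binds between each quinone carbonyl and its peri acetal oxygen (C4=O with C5–O, C1=O with C8–O), bromide removes the CH2OMe group, and the reagent is mild enough for both esters and the alkene and does not touch C1'.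

## Compound list
1 | bromohydroquinone | Oc1ccc(O)c(Br)c1 | starting material
2 | 2-bromo-1,4-bis(methoxymethoxy)benzene | COCOc1ccc(OCOC)c(Br)c1 | intermediate
3 | furan-3-carbaldehyde | O=Cc1ccoc1 | starting material
4 | (1S)-1-(furan-3-yl)but-3-enyl diisopinocampheylborinate (not isolated) | O([C@@H](CC=C)c1ccoc1)B([C@@H]1C[C@@H]2C[C@H]([C@H]1C)C2(C)C)[C@@H]1C[C@@H]2C[C@H]([C@H]1C)C2(C)C | intermediate
5 | (1S)-1-(furan-3-yl)but-3-en-1-ol | O[C@@H](CC=C)c1ccoc1 | intermediate
6 | (1S)-1-(furan-3-yl)-4-methylpent-3-en-1-ol | O[C@@H](CC=C(C)C)c1ccoc1 | intermediate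
7 | tert-butyl{[(1S)-1-(furan-3-yl)-4-methylpent-3-enyl]oxy}dimethylsilane | CC(C)(C)[Si](C)(C)O[C@@H](CC=C(C)C)c1ccoc1 | intermediate
8 | 2-bromo-3-lithio-1,4-bis(methoxymethoxy)benzene (not isolated) | COCOc1ccc(OCOC)c([Li])c1Br | intermediate
9 | 3,6-bis(methoxymethoxy)benzyne (not isolated) | COCOC1=CC=C(OCOC)C#C1 | intermediate
10 | 2-[(1S)-1-(tert-butyldimethylsilyloxy)-4-methylpent-3-enyl]-5,8-bis(methoxymethoxy)-1,4-dihydro-1,4-epoxynaphthalene; (1R,4S) form drawn, the (1S,4R) form is made and carried on with it | CC(C)(C)[Si](C)(C)O[C@@H](CC=C(C)C)C1=C[C@@H]2O[C@H]1c1c(OCOC)ccc(OCOC)c12 | intermediate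
11 | 2-[(1S)-1-(tert-butyldimethylsilyloxy)-4-methylpent-3-enyl]-5,8-bis(methoxymethoxy)naphthalen-1-ol | CC(C)(C)[Si](C)(C)O[C@@H](CC=C(C)C)c1ccc2c(OCOC)ccc(OCOC)c2c1O | intermediate
12 | 2-[(1S)-1-(tert-butyldimethylsilyloxy)-4-methylpent-3-enyl]-5,8-bis(methoxymethoxy)naphthalene-1,4-dione | CC(C)(C)[Si](C)(C)O[C@@H](CC=C(C)C)C1=CC(=O)c2c(OCOC)ccc(OCOC)c2C1=O | intermediate
13 | 2-[(1S)-1-hydroxy-4-methylpent-3-enyl]-5,8-bis(methoxymethoxy)naphthalene-1,4-dione | O[C@@H](CC=C(C)C)C1=CC(=O)c2c(OCOC)ccc(OCOC)c2C1=O | intermediate
14 | 3-hydroxy-3-methylbutanoic acid | CC(C)(O)CC(=O)O | starting material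
15 | 3-acetoxy-3-methylbutanoic acid | CC(=O)OC(C)(C)CC(=O)O | intermediate
16 | O-(3-acetoxy-3-methylbutanoyl)-N,N'-dicyclohexylisourea (not isolated) | CC(=O)OC(C)(C)CC(=O)OC(=NC1CCCCC1)NC1CCCCC1 | intermediate
17 | (1S)-1-[5,8-bis(methoxymethoxy)-1,4-dioxo-1,4-dihydronaphthalen-2-yl]-4-methylpent-3-enyl 3-acetoxy-3-methylbutanoate | CC(=O)OC(C)(C)CC(=O)O[C@@H](CC=C(C)C)C1=CC(=O)c2c(OCOC)ccc(OCOC)c2C1=O | intermediate
18 | (1S)-1-(5,8-dihydroxy-1,4-dioxo-1,4-dihydronaphthalen-2-yl)-4-methylpent-3-enyl 3-acetoxy-3-methylbutanoate | CC(=O)OC(C)(C)CC(=O)O[C@@H](CC=C(C)C)C1=CC(=O)c2c(O)ccc(O)c2C1=O | target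

## Step count and risks
Total step count: 11.
Longest linear sequence: 9 steps (3 → 5 → 6 → 7 → 10 → 11 → 12 → 13 → 17 → 18; steps 2, 3, 4, 5, 6, 7, 8, 10, 11).

**Step 6.**
- What may go wrong: once the electron-rich naphthol has formed, the acid may ionise the benzylic C1'–O bond ortho to the free hydroxyl (quinone-methide pathway). That would erode or destroy C1' and allow cyclisation onto the prenyl alkene. Premature loss of the acetals is a second risk.
- Fallback: it sets out from furan 7 and comes back at quinone 12. It places an oxygen on the furan so that the bridge opens without any acid.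
- C–H borylation of 7 with B2pin2, [Ir(OMe)(cod)]2 and 4,4'-di-tert-butyl-2,2'-bipyridine should take place at the unhindered α-position. This gives 2-{4-[(1S)-1-(tert-butyldimethylsilyloxy)-4-methylpent-3-enyl]furan-2-yl}-4,4,5,5-tetramethyl-1,3,2-dioxaborolane F2. Which α-position reacts does not matter, because the aryne is symmetrical.
- NaBO3 in THF–H2O oxidises the C–B bond, and the hydroxyfuran tautomerises to 4-[(1S)-1-(tert-butyldimethylsilyloxy)-4-methylpent-3-enyl]furan-2(5H)-one F3.
- TIPSOTf and Et3N then give {4-[(1S)-1-(tert-butyldimethylsilyloxy)-4-methylpent-3-enyl]furan-2-yl}oxytriisopropylsilane F4.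
- Aryne 9, made from 2 and LDA through 8 as in step 5, adds to F4 to give the C4-(triisopropylsilyloxy) bridged ketal F5. This should open on its own, pushed by the silyloxy oxygen, to 2-[(1S)-1-(tert-butyldimethylsilyloxy)-4-methylpent-3-enyl]-5,8-bis(methoxymethoxy)-4-(triisopropylsilyloxy)naphthalen-1-ol F6.
- PhI(OAc)2 in MeCN–H2O oxidises this hydroquinone monoether to 12, so steps 6 and 7 are both replaced.

**Step 5.**
- What may go wrong: diisopropylamine, LDA or aryllithium 8 may capture the aryne faster than the hindered furan does, and the furan may be partly metalated. The valuable furan would then be consumed incompletely.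
- Fallback: it sets out from 2 and comes back at aryllithium 8. It separates metalation from aryne release.
- Bromide 2 is deprotonated with LDA in THF at −78 °C, and the cold aryllithium is quenched with I2. This gives 2-bromo-3-iodo-1,4-bis(methoxymethoxy)benzene F1, which is purified free of amine.
- n-BuLi is then added at −78 °C to F1 and 7 in toluene–THF. Iodine–lithium exchange is faster than any deprotonation and regenerates 8 with no amine in the flask.
- Aryne 9 then meets only the furan, and nearly equimolar amounts of the partners can be used on the way to 10.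

**Step 11.**
- What may go wrong: once the naphthazarin is unveiled, its electron-rich tautomer may help the C1' ester to ionise. The tertiary acetate may be lost by elimination, or acetal cleavage may stop halfway.
- Fallback: it sets out from alcohol 13 and comes back at target 18. It reverses the order of the last two operations so that the ester never meets the deprotection.
- The acetals of 13 are removed with dilute HCl in THF–iPrOH at rt to give alkannin F7.
- The side-chain hydroxyl of F7 is then acylated selectively with 15, DCC and catalytic DMAP (through 16). The two peri phenols are tied up in hydrogen bonds to the quinone carbonyls and are known not to compete under these conditions.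

## Further compounds
F1 | step 5 | 2-bromo-3-iodo-1,4-bis(methoxymethoxy)benzene | COCOc1ccc(OCOC)c(I)c1Br
F2 | step 6 | 2-{4-[(1S)-1-(tert-butyldimethylsilyloxy)-4-methylpent-3-enyl]furan-2-yl}-4,4,5,5-tetramethyl-1,3,2-dioxaborolane | CC(C)(C)[Si](C)(C)O[C@@H](CC=C(C)C)c1coc(B2OC(C)(C)C(C)(C)O2)c1
F3 | step 6 | 4-[(1S)-1-(tert-butyldimethylsilyloxy)-4-methylpent-3-enyl]furan-2(5H)-one | CC(C)(C)[Si](C)(C)O[C@@H](CC=C(C)C)C1=CC(=O)OC1
F4 | step 6 | {4-[(1S)-1-(tert-butyldimethylsilyloxy)-4-methylpent-3-enyl]furan-2-yl}oxytriisopropylsilane | CC(C)(C)[Si](C)(C)O[C@@H](CC=C(C)C)c1coc(O[Si](C(C)C)(C(C)C)C(C)C)c1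
F5 | step 6 | C4-(triisopropylsilyloxy) bridged ketal, the 4-silyloxy analogue of 10 (one bridgehead diastereomer drawn, not isolated) | CC(C)(C)[Si](C)(C)O[C@@H](CC=C(C)C)C1=C[C@]2(O[Si](C(C)C)(C(C)C)C(C)C)O[C@H]1c1c(OCOC)ccc(OCOC)c12
F6 | step 6 | 2-[(1S)-1-(tert-butyldimethylsilyloxy)-4-methylpent-3-enyl]-5,8-bis(methoxymethoxy)-4-(triisopropylsilyloxy)naphthalen-1-ol | CC(C)(C)[Si](C)(C)O[C@@H](CC=C(C)C)c1cc(O[Si](C(C)C)(C(C)C)C(C)C)c2c(OCOC)ccc(OCOC)c2c1O
F7 | step 11 | alkannin, 5,8-dihydroxy-2-[(1S)-1-hydroxy-4-methylpent-3-enyl]naphthalene-1,4-dione | O[C@@H](CC=C(C)C)C1=CC(=O)c2c(O)ccc(O)c2C1=O
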